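The runs are simulated with constants of no real substance, noise included.

The E left in the north-east run at 69 h is 0.268 M of the 0.500 M charged, and this leftover is reached from below, since the reading at 12 h was 0.124 M. E comes back, which reads as a bound form of E with Q, the resting state of E while Q lasts, that releases E as free Q falls. Added Z does not alter this: the south-west run, charged with 0.150 M of Z, ends at 0.269 M, a difference within the scatter of 0.004 M.

| flask | E | Q | Z | time |
|---|---|---|---|---|
| north-east | 0.500 M | 1.25 M |  |  |
| south-east | 0.250 M | 1.00 M |  |  |
| west | 1.50 M | 1.25 M |  |  |
| south-west | 0.500 M | 1.25 M | 0.150 M |  |
| east | 0.500 M | 3.10 M |  | 69 h |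

| run | time / h | [E] / M |
|---|---|---|
| north-east run | 12 | 0.124 |
| north-east run | 23 | 0.197 |
| north-east run | 34 | 0.231 |
| north-east run | 46 | 0.256 |
| north-east run | 58 | 0.272 |
| north-east run | 69 | 0.268 |
| south-east run | 12 | 0.070 |
| south-east run | 23 | 0.108 |
| south-east run | 34 | 0.130 |
| south-east run | 46 | 0.150 |
| south-east run | 58 | 0.153 |
| south-east run | 69 | 0.156 |
| west run | 12 | 0.561 |
| west run | 23 | 0.631 |
| west run | 34 | 0.687 |
| west run | 46 | 0.724 |
| west run | 58 | 0.747 |
| west run | 69 | 0.763 |
| south-west run | 12 | 0.131 |
| south-west run | 23 | 0.196 |
| south-west run | 34 | 0.234 |
| south-west run | 46 | 0.261 |
| south-west run | 58 | 0.270 |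
| south-west run | 69 | 0.269 |

(standard deviation of a reading: 0.004 M)

* reaction order in [Q] at the outset, round the charge of the north-east run, defined at two percent of the E turned into Z
* reaction order in [E] at the outset, round the charge of the north-east run, defined at two percent of the E turned into Z (one fixed amount of Z, the same in the runs compared)
* E in the east run at 69 h, as a share of the E charged
* which of these the readings show (the product speeds the reaction / the substrate is lost by itself / nothing beyond the main steps / the second partner is lost by itself / the product decays)

- Overall: E + Q -> Z.
- Constant volume, constant temperature.
- "The second partner" is Q.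
- An order is taken over about fifteen percent of the charge, up and down.

A bench rule says that the share of E turned follows the Q charged. By 69 h the north-east run reads 46.4% of its E gone, which is 0.371 /M of share per unit of Q, and the south-east run gives 0.376 /M, so the rule fits these two runs. The border appears in the ratio of the Q charges, east over north-east, 2.48: the rule would turn 115% of the E, more than the whole charge.

A better measure is the burn, the natural logarithm of E charged over E left, which reads 0.624 in the north-east run at 69 h. Suppose that the binding stays in balance and that free Q is lost at a steady fraction per hour. If the Q held in the bound form is also neglected, the burn then grows in proportion to the logarithm of one plus the binding constant times the Q charged. Counting the E missing at 12 h in the north-east run as bound gives a crude binding constant of 3.47 /M, and with it the reckoning leaves the east run 39.9% of its E. Very strong binding leaves the burn unchanged, and the reckoning then gives 53.6%. This reckoning commits to the middle, 46.8%.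

The forecast says 42% (range 35% to 50%), lower than this reckoning, with orders of 0.26 in Q and 0.92 in E, and its verdict is that the second partner is lost by itself: “Free Q dies by itself”.

The flask gives 47.4%, orders of 0.12 in Q and 0.99 in E, and the verdict that the second partner is lost by itself.

    E + Q ⇌ J, settled at all times (17.90 /M)
    E + Q → Z (0.4320 /M/h)
    Q → Gy (0.1904 /h)

The burn of the east run comes to 0.746, larger than the north-east reading of 0.624 by a factor of 1.20, while the Q charged grew by a factor of 2.48. The loss of Q to Gy holds it down. The same east flask without that loss keeps 0.412% of its E, a burn of 5.49.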